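**Retrosynthetic overview**
1. Target 24 ⇐ tertiary alcohol 22 (C3–OH → C3–Cl, steered by the neighbouring C2 bromine) ⇐ α-bromo ketone 21 ⇐ spiro enone 19.
2. Ring B (closed last) ⇐ intramolecular aldol condensation of keto aldehyde 18, made by Michael union of aldehyde 7 (fragment 1, ring A) with silyl enone 16 (fragment 2).
3. Ring A (closed first) ⇐ enantiospecific bromonium cyclisation of bromohydrin 3 ⇐ Shi epoxide 2 of geranyl acetate 1.
4. Fragment 2 ⇐ Et3SiCl, CH2=CHMgBr and acetaldehyde.

Assumption: all spiro compounds are named with one fixed spiro[5.5]undecane numbering (ring B = C1–C5, spiro carbon = C6, ring A = C7–C11), so the target is (2R,3R,6R,10S)-2,10-dibromo-3-chloro-3,7,11,11-tetramethylspiro[5.5]undec-7-ene; purchasable reagents (Shi ketone, Oxone and the like) are not counted as steps.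

**Fragment 1 (ring A aldehyde)**

Step 1
Reactants: 1 geranyl acetate
Product: 2 (2E)-5-[(2R)-3,3-dimethyloxiran-2-yl]-3-methylpent-2-en-1-yl acetate
Conditions: D-fructose-derived Shi ketone (30 mol %), Oxone (2KHSO5·KHSO4·K2SO4), K2CO3, Bu4NHSO4, Na2B4O7 buffer, MeCN/(MeO)2CH2/H2O, 0 °C
Reagents that add atoms: potassium peroxymonosulfate (active part of Oxone), [K+].[O-]S(=O)(=O)OO
Why: Shi asymmetric epoxidation, in which the chiral dioxirane attacks only the electron-rich 6,7-olefin (the 2,3-olefin is deactivated by the allylic acetate) and sets the R epoxide carbon through the spiro transition state (about 90% ee expected, to be raised by recrystallising bromo ketone 21).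

Step 2
Reactants: 2 (2E)-5-[(2R)-3,3-dimethyloxiran-2-yl]-3-methylpent-2-en-1-yl acetate
Product: 3 (2E,6S)-6-bromo-7-hydroxy-3,7-dimethyloct-2-en-1-yl acetate
Conditions: Li2NiBr4 (THF solution), THF, 0 → 23 °C; pH 7 buffer work-up
Reagents that add atoms: dilithium tetrabromonickelate, [Li+].[Li+].[Ni+2].[Br-].[Br-].[Br-].[Br-]
Why: Regioselective SN2 epoxide opening, the soft bromide attacking the less substituted carbon with inversion to give the 6S secondary bromide next to a tertiary alcohol.

Step 3
Reactants: 3 (2E,6S)-6-bromo-7-hydroxy-3,7-dimethyloct-2-en-1-yl acetate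
Product: 5 [(1R,5S)-5-bromo-2,6,6-trimethylcyclohex-2-en-1-yl]methyl acetate, via bromonium ion 4 (not isolated)
Conditions: CF3SO3H (5 mol %), (CF3)2CHOH/CH2Cl2 1:1, −40 → −10 °C
Reagents that add atoms: none
Why: Enantiospecific bromonium-initiated cation–olefin cyclisation, in which acid ionises the tertiary carbinol with anchimeric help of the neighbouring bromine to give 4, the E-alkene attacks its tertiary carbon through a chair transition state (Br and CH2OAc both equatorial, hence cis; the C–Br centre is untouched) and proton loss gives mainly the endocyclic olefin (any exocyclic isomer is removed on AgNO3-impregnated silica).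

Step 4
Reactants: 5 [(1R,5S)-5-bromo-2,6,6-trimethylcyclohex-2-en-1-yl]methyl acetate
Product: 6 [(1R,5S)-5-bromo-2,6,6-trimethylcyclohex-2-en-1-yl]methanol
Conditions: K2CO3 (cat.), MeOH, 0 °C
Reagents that add atoms: none
Why: Base-catalysed transesterification frees the primary alcohol while the hindered equatorial neopentyl bromide (no antiperiplanar β-hydrogen) survives.

Step 5
Reactants: 6 [(1R,5S)-5-bromo-2,6,6-trimethylcyclohex-2-en-1-yl]methanol
Product: 7 (1R,5S)-5-bromo-2,6,6-trimethylcyclohex-2-ene-1-carbaldehyde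
Conditions: Dess–Martin periodinane, NaHCO3, CH2Cl2, 0 °C
Reagents that add atoms: none
Why: Buffered Dess–Martin oxidation gives the β,γ-unsaturated aldehyde without olefin migration (its C1 centre is erased in step 11 anyway).

**Fragment 2 (silyl enone)**

Step 6
Reactants: 8 chlorotriethylsilane; 9 vinylmagnesium bromide (CH2=CHMgBr)
Product: 10 triethyl(vinyl)silane
Conditions: THF, 0 °C → reflux
Reagents that add atoms: none
Why: Nucleophilic substitution at silicon by the vinyl Grignard reagent.

Step 7
Reactants: 10 triethyl(vinyl)silane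
Product: 11 (1,2-dibromoethyl)triethylsilane (racemic)
Conditions: Br2, CH2Cl2, −78 °C
Reagents that add atoms: bromine, BrBr
Why: Electrophilic anti addition of bromine to the vinylsilane.

Step 8
Reactants: 11 (1,2-dibromoethyl)triethylsilane
Product: 12 (1-bromovinyl)triethylsilane
Conditions: Et2NH (neat), reflux
Reagents that add atoms: none
Why: Amine-induced E2 dehydrobromination removes the acidified α-silyl proton and the primary bromide, leaving the 1-bromovinylsilane.

Step 9
Reactants: 12 (1-bromovinyl)triethylsilane; 13 acetaldehyde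
Product: 15 3-(triethylsilyl)but-3-en-2-ol (racemic), via Grignard reagent 14 (not isolated)
Conditions: Mg, THF, reflux; then 13, −20 → 0 °C; NH4Cl (aq)
Reagents that add atoms: none
Why: Grignard formation at the vinylic C–Br bond and 1,2-addition to the aldehyde; the racemic carbinol centre is removed in step 10.

Step 10
Reactants: 15 3-(triethylsilyl)but-3-en-2-ol
Product: 16 3-(triethylsilyl)but-3-en-2-one
Conditions: Dess–Martin periodinane, CH2Cl2, 0 → 23 °C
Reagents that add atoms: none
Why: Dess–Martin oxidation of the allylic alcohol gives the Stork–Ganem α-silyl enone, whose silicon stabilises the Michael-adduct enolate and suppresses polymerisation.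

**Fragment union and completion**

Step 11
Reactants: 7 (1R,5S)-5-bromo-2,6,6-trimethylcyclohex-2-ene-1-carbaldehyde; 16 3-(triethylsilyl)but-3-en-2-one
Product: 19 (6R,10S)-10-bromo-7,11,11-trimethylspiro[5.5]undeca-1,7-dien-3-one, via silyl keto aldehyde 17 (not isolated), via keto aldehyde 18 (not isolated)
Conditions: KN(SiMe3)2, THF, −78 °C; 16, −78 → −30 °C; then KOH, MeOH/H2O, 0 → 23 °C
Reagents that add atoms: none
Why: Stork–Ganem Robinson spiroannulation, in which α-deprotonation gives the endocyclic dienolate, Michael addition at its α-carbon occurs trans to the bromine (the face opposite the pseudoaxial gem-dimethyl methyl that lies on the bromine side) to set the quaternary centre (future spiro C6, R), and KOH then removes silicon and closes ring B by intramolecular aldol condensation of the methyl ketone onto the neopentyl aldehyde (minor C6 epimer removed by chromatography).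

Step 12
Reactants: 19 (6R,10S)-10-bromo-7,11,11-trimethylspiro[5.5]undeca-1,7-dien-3-one
Product: 21 (2R,6R,10S)-2,10-dibromo-7,11,11-trimethylspiro[5.5]undec-7-en-3-one, via silyl enol ether 20 (not isolated)
Conditions: RhCl(PPh3)3 (2 mol %), Et3SiH, THF, 50 °C; then NBS, THF, −78 °C; then LiBr, acetone, 23 °C
Reagents that add atoms: N-bromosuccinimide, O=C1CCC(=O)N1Br
Why: Ojima 1,4-hydrosilylation gives the regiodefined enol ether, and its bromination from the face away from the axial C7 carbon (whose methyl covers the other face), backed by bromide-mediated equilibration, gives the equatorial 2R bromide, the axial epimer being destabilised by a 1,3-diaxial clash with C7.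

Step 13
Reactants: 21 (2R,6R,10S)-2,10-dibromo-7,11,11-trimethylspiro[5.5]undec-7-en-3-one
Product: 22 (2R,3S,6R,10S)-2,10-dibromo-3,7,11,11-tetramethylspiro[5.5]undec-7-en-3-ol
Conditions: CeCl3 (anhydrous), MeMgBr, THF, −78 °C; AcOH quench at −78 °C
Reagents that add atoms: methylmagnesium bromide, C[Mg]Br
Why: Imamoto organocerium 1,2-addition, non-basic enough to spare the α-bromo ketone, with equatorial attack expected to give the axial alcohol (3S); this carbinol configuration is inconsequential because both epimers ionise to the same cation in step 14.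

Step 14
Reactants: 22 (2R,3S,6R,10S)-2,10-dibromo-3,7,11,11-tetramethylspiro[5.5]undec-7-en-3-ol
Product: 24 (2R,3R,6R,10S)-2,10-dibromo-3-chloro-3,7,11,11-tetramethylspiro[5.5]undec-7-ene, via chlorosulfite 23 (not isolated)
Conditions: SOCl2, CH2Cl2, −30 → 0 °C
Reagents that add atoms: thionyl chloride, O=S(Cl)Cl
Why: Winstein-type neighbouring-group substitution, in which the tertiary chlorosulfite ionises, the C2 bromine bridges the cation from its own face and chloride opens the bromonium at the tertiary C3 anti to bromine, giving the trans bromochloride (3R).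

**Compound list**
1 | geranyl acetate, (2E)-3,7-dimethylocta-2,6-dien-1-yl acetate | CC(C)=CCC/C(C)=C/COC(C)=O | starting material
2 | (2E)-5-[(2R)-3,3-dimethyloxiran-2-yl]-3-methylpent-2-en-1-yl acetate | CC(=O)OC/C=C(\C)CC[C@H]1OC1(C)C | intermediate
3 | (2E,6S)-6-bromo-7-hydroxy-3,7-dimethyloct-2-en-1-yl acetate | CC(=O)OC/C=C(\C)CC[C@H](Br)C(C)(C)O | intermediate
4 | (2S)-2-[(3E)-5-acetoxy-3-methylpent-3-en-1-yl]-3,3-dimethylbromiranium ion | CC(=O)OC/C=C(\C)CC[C@@H]1[Br+]C1(C)C | intermediate
5 | [(1R,5S)-5-bromo-2,6,6-trimethylcyclohex-2-en-1-yl]methyl acetate | CC(=O)OC[C@@H]1C(C)=CC[C@H](Br)C1(C)C | intermediate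
6 | [(1R,5S)-5-bromo-2,6,6-trimethylcyclohex-2-en-1-yl]methanol | OC[C@@H]1C(C)=CC[C@H](Br)C1(C)C | intermediate
7 | (1R,5S)-5-bromo-2,6,6-trimethylcyclohex-2-ene-1-carbaldehyde | O=C[C@@H]1C(C)=CC[C@H](Br)C1(C)C | intermediate
8 | chlorotriethylsilane | CC[Si](Cl)(CC)CC | starting material
9 | vinylmagnesium bromide | C=C[Mg]Br | starting material
10 | triethyl(vinyl)silane | CC[Si](CC)(CC)C=C | intermediate
11 | (1,2-dibromoethyl)triethylsilane (racemic) | CC[Si](CC)(CC)C(Br)CBr | intermediate
12 | (1-bromovinyl)triethylsilane | CC[Si](CC)(CC)C(Br)=C | intermediate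
13 | acetaldehyde | CC=O | starting material
14 | [1-(triethylsilyl)vinyl]magnesium bromide | CC[Si](CC)(CC)C(=C)[Mg]Br | intermediate
15 | 3-(triethylsilyl)but-3-en-2-ol (racemic) | CC(O)C(=C)[Si](CC)(CC)CC | intermediate
16 | 3-(triethylsilyl)but-3-en-2-one | CC(=O)C(=C)[Si](CC)(CC)CC | intermediate
17 | (1R,5S)-5-bromo-2,6,6-trimethyl-1-[3-oxo-2-(triethylsilyl)butyl]cyclohex-2-ene-1-carbaldehyde (epimers at the silicon-bearing carbon) | CC1=CC[C@H](Br)C(C)(C)[C@@]1(C=O)CC([Si](CC)(CC)CC)C(C)=O | intermediate
18 | (1R,5S)-5-bromo-2,6,6-trimethyl-1-(3-oxobutyl)cyclohex-2-ene-1-carbaldehyde | CC1=CC[C@H](Br)C(C)(C)[C@@]1(C=O)CCC(C)=O | intermediate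
19 | (6R,10S)-10-bromo-7,11,11-trimethylspiro[5.5]undeca-1,7-dien-3-one | CC1=CC[C@H](Br)C(C)(C)[C@@]12CCC(=O)C=C2 | intermediate
20 | triethyl{[(6R,10S)-10-bromo-7,11,11-trimethylspiro[5.5]undeca-2,7-dien-3-yl]oxy}silane | CC1=CC[C@H](Br)C(C)(C)[C@@]12CCC(O[Si](CC)(CC)CC)=CC2 | intermediate
21 | (2R,6R,10S)-2,10-dibromo-7,11,11-trimethylspiro[5.5]undec-7-en-3-one | CC1=CC[C@H](Br)C(C)(C)[C@@]12CCC(=O)[C@H](Br)C2 | intermediate
22 | (2R,3S,6R,10S)-2,10-dibromo-3,7,11,11-tetramethylspiro[5.5]undec-7-en-3-ol | CC1=CC[C@H](Br)C(C)(C)[C@@]12CC[C@](C)(O)[C@H](Br)C2 | intermediate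
23 | (2R,3S,6R,10S)-2,10-dibromo-3,7,11,11-tetramethylspiro[5.5]undec-7-en-3-yl chlorosulfite | CC1=CC[C@H](Br)C(C)(C)[C@@]12CC[C@](C)(OS(Cl)=O)[C@H](Br)C2 | intermediate
24 | (2R,3R,6R,10S)-2,10-dibromo-3-chloro-3,7,11,11-tetramethylspiro[5.5]undec-7-ene | CC1=CC[C@H](Br)C(C)(C)[C@@]12CC[C@@](C)(Cl)[C@H](Br)C2 | target

**Totals**
Total step count: 14. Longest linear sequence: 9 (steps 1–5 then 11–14; the other branch, steps 6–10 then 11–14, is also 9).

**Steps most likely to fail and fallbacks**

Step 3 (direct acid ionisation in the presence of an allylic acetate; olefin regiochemistry at termination). The fallback sets out from 3 and comes back at 5. SOCl2 in CH2Cl2 at −20 °C converts the tertiary alcohol, with retention through the same bridged ion, into the bromochloride (2E,6S)-6-bromo-7-chloro-3,7-dimethyloct-2-en-1-yl acetate F1. Stirring F1 in (CF3)2CHOH at 23 °C without added acid ionises the tertiary chloride solvolytically to bromonium ion 4, which cyclises to 5, so the allylic acetate never meets CF3SO3H.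

Step 11 (Michael addition of a very hindered dienolate; face selectivity; retro-Michael under base). The fallback sets out from 7 and comes back at 18. TBSOTf/Et3N in CH2Cl2 at 0 °C gives the silyl dienol ether tert-butyl{[(5S)-5-bromo-2,6,6-trimethylcyclohex-2-en-1-ylidene]methoxy}dimethylsilane F2 (E/Z mixture). A Mukaiyama–Michael addition of F2 to commercial methyl vinyl ketone (BF3·OEt2, CH2Cl2, −78 °C) gives keto aldehyde 18 after aqueous work-up, and 18 is closed to 19 with KOH/MeOH as in step 11. This replaces the basic metal dienolate and the silyl enone by a Lewis-acid-driven addition of a neutral nucleophile.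

Step 14 (tertiary chloride formation may be undercut by E1 elimination or HCl addition to the ring A olefin). The fallback sets out from 19 and comes back at 24. Conjugate reduction with LiBH(s-Bu)3 and trapping with PhNTf2 gives the enol triflate (6R,10S)-10-bromo-7,11,11-trimethylspiro[5.5]undeca-2,7-dien-3-yl trifluoromethanesulfonate F3. Methylation with AlMe3 and Pd(PPh3)4 (cat.) gives the diene (6R,10S)-10-bromo-3,7,11,11-tetramethylspiro[5.5]undeca-2,7-diene F4. Bu4NBrCl2 in CH2Cl2 at −78 °C then adds Br and Cl anti across the less hindered ring B olefin, bromine entering at C2 from the face away from the axial C7 methyl and chloride at the tertiary C3, to give 24 directly.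

**Further compounds**
F1 | step 3 | (2E,6S)-6-bromo-7-chloro-3,7-dimethyloct-2-en-1-yl acetate | CC(=O)OC/C=C(\C)CC[C@H](Br)C(C)(C)Cl
F2 | step 11 | tert-butyl{[(5S)-5-bromo-2,6,6-trimethylcyclohex-2-en-1-ylidene]methoxy}dimethylsilane | CC1=CC[C@H](Br)C(C)(C)C1=CO[Si](C)(C)C(C)(C)C
F3 | step 14 | (6R,10S)-10-bromo-7,11,11-trimethylspiro[5.5]undeca-2,7-dien-3-yl trifluoromethanesulfonate | CC1=CC[C@H](Br)C(C)(C)[C@@]12CCC(OS(=O)(=O)C(F)(F)F)=CC2
F4 | step 14 | (6R,10S)-10-bromo-3,7,11,11-tetramethylspiro[5.5]undeca-2,7-diene | CC1=CC[C@H](Br)C(C)(C)[C@@]12CCC(C)=CC2
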